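**Retrosynthetic overview**

- The last C–C bond is a Stille coupling at the butenolide α-carbon: an epoxy vinylstannane joins an α-bromo-γ-ylidenebutenolide that already carries the polyene and the acetylenic ring; desilylation ends the route.
- The polyene is cut at C13=C14 (Wittig) into a dienynal bearing the acetylenic ring (C1–C13) and a butenolide phosphonium salt (C14 onward).
- Both halves grow from the same enynol, (E)-3-methylpent-2-en-4-yn-1-ol: Sonogashira, oxidation and C2 Wittig on one side; Pd/Cu alkynylation–lactonisation of (E)-2,3-dibromoacrylic acid on the other.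
- Both six-membered rings come from one enol triflate, made from achiral ketoisophorone by organocatalytic transfer hydrogenation (first stereocentre), relay reduction, silylation and triflation; the epoxide stereocentres are set by a chiral-dioxirane epoxidation of a dienylstannane.
- Ring order: the two carbocycles are present from the start, the oxirane is closed in step 6, the butenolide in step 11.

Assumption: both hands of each chiral organocatalyst are available, and the hand written in a step is the one predicted by the model named there, to be verified on the first batch (rotation of known (6R)-levodione, NOE of the epoxide); chain locants count from the acetylenic ring (C7≡C8 … C13=C14), primed locants (C3', C5', C6') belong to the epoxide ring, TBS = tert-butyldimethylsilyl.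

**Step 1**
Reactants: 1 2,6,6-trimethylcyclohex-2-ene-1,4-dione (ketoisophorone)
Product: 2 (6R)-2,2,6-trimethylcyclohexane-1,4-dione ((R)-levodione)
Conditions: L-valine tert-butyl ester·(R)-TRIP phosphate salt (5 mol%), Hantzsch ester (diethyl 2,6-dimethyl-1,4-dihydropyridine-3,5-dicarboxylate, 1.2 equiv), Bu2O, 60 °C
Reagents that add atoms: none
Why: Iminium-type organocatalytic transfer hydrogenation, in which the primary amine condenses with the less hindered C4 carbonyl and the chiral phosphate counter-anion steers hydride from the dihydropyridine to one face of the methyl-bearing β-carbon, setting C6 as R, the first stereocentre, from an achiral enedione.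

**Step 2**
Reactants: 2 (6R)-2,2,6-trimethylcyclohexane-1,4-dione
Product: 3 (4R,6R)-4-hydroxy-2,2,6-trimethylcyclohexan-1-one (actinol)
Conditions: LiBH(sBu)3 (L-Selectride, 1.1 equiv), THF, −78 °C; then H2O; recrystallise
Reagents that add atoms: none
Why: Diastereoselective hydride reduction, in which the bulky borohydride attacks the 3,3,5-trimethylcyclohexanone-like C4 carbonyl from the equatorial side (the axial side is blocked by the axial C2 methyl) to give the axial alcohol trans to the C6 methyl (4R), while the C1 carbonyl flanked by two substituted carbons is left alone.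

**Step 3**
Reactants: 3 (4R,6R)-4-hydroxy-2,2,6-trimethylcyclohexan-1-one
Product: 4 (4R,6R)-4-[(tert-butyldimethylsilyl)oxy]-2,2,6-trimethylcyclohexan-1-one
Conditions: TBSCl, imidazole, DMF, rt
Reagents that add atoms: tert-butyldimethylsilyl chloride (TBSCl), CC(C)(C)[Si](C)(C)Cl
Why: Standard silyl ether formation that masks the only acidic proton before enolate chemistry and touches no stereocentre.

**Step 4**
Reactants: 4 (4R,6R)-4-[(tert-butyldimethylsilyl)oxy]-2,2,6-trimethylcyclohexan-1-one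
Product: 6 (4R)-4-[(tert-butyldimethylsilyl)oxy]-2,6,6-trimethylcyclohex-1-en-1-yl trifluoromethanesulfonate, via lithium enolate 5 (not isolated)
Conditions: LiN(iPr)2 (LDA), THF, −78 °C; then PhNTf2, −78 °C → rt
Reagents that add atoms: N-phenylbis(trifluoromethanesulfonimide) (PhNTf2), O=S(=O)(N(c1ccccc1)S(=O)(=O)C(F)(F)F)C(F)(F)F
Why: Enolate O-triflation, regiochemically unambiguous because C6 is the only enolisable position; the relay stereocentre C6 is erased by design and the silyloxy carbon (R) is untouched.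

**Step 5**
Reactants: 6 (4R)-4-[(tert-butyldimethylsilyl)oxy]-2,6,6-trimethylcyclohex-1-en-1-yl trifluoromethanesulfonate; 7 (E)-1,2-bis(tributylstannyl)ethene (2.5 equiv)
Product: 8 tributyl{(E)-2-[(4R)-4-[(tert-butyldimethylsilyl)oxy]-2,6,6-trimethylcyclohex-1-en-1-yl]ethenyl}stannane
Conditions: Pd(PPh3)4 (5 mol%), LiCl (3 equiv), THF, 65 °C
Reagents that add atoms: none
Why: Stille coupling of an alkenyl triflate with retention of the E geometry, where the excess of 7 and the hindered product secure mono-coupling.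

**Step 6**
Reactants: 8 tributyl{(E)-2-[(4R)-4-[(tert-butyldimethylsilyl)oxy]-2,6,6-trimethylcyclohex-1-en-1-yl]ethenyl}stannane
Product: 9 tributyl{(E)-2-[(1S,4S,6R)-4-[(tert-butyldimethylsilyl)oxy]-2,2,6-trimethyl-7-oxabicyclo[4.1.0]heptan-1-yl]ethenyl}stannane
Conditions: D-fructose-derived Shi ketone (1,2:4,5-di-O-isopropylidene-β-D-erythro-2,3-hexodiulo-2,6-pyranose, 30 mol%), Oxone (2KHSO5·KHSO4·K2SO4), K2CO3, Bu4NHSO4 (cat.), MeCN/dimethoxymethane/aq. Na2B4O7 buffer (pH 10.5), −10 → 0 °C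
Reagents that add atoms: potassium peroxymonosulfate (KHSO5, the active salt of Oxone), [K+].[O-]S(=O)(=O)OO
Why: Proposed new method: the chiral dioxirane formed from the ketone and KHSO5 transfers oxygen through the usual spiro transition state to the ring C5'=C6' bond, the most electron-rich alkene (tetrasubstituted and twisted out of conjugation with the stannylvinyl group, whose C–Sn bond tolerates electrophilic oxygen transfer), on the face anti to the C3' silyloxy group, setting C5' (R) and C6' (S) in one event; the facial sense is taken from 1-arylcyclohexenes (stannylvinyl in the place of aryl, the C5' methyl in the place of the olefinic hydrogen), the catalyst must override the modest syn preference that peracids show on this ring, and the closest known reaction is the Shi epoxidation of trisubstituted and conjugated olefins, which has not been shown on 2,6,6-trimethylcyclohexenyl dienes or on alkenylstannanes.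

**Step 7**
Reactants: 6 (4R)-4-[(tert-butyldimethylsilyl)oxy]-2,6,6-trimethylcyclohex-1-en-1-yl trifluoromethanesulfonate; 10 (2E)-3-methylpent-2-en-4-yn-1-ol
Product: 11 (2E)-5-[(4R)-4-[(tert-butyldimethylsilyl)oxy]-2,6,6-trimethylcyclohex-1-en-1-yl]-3-methylpent-2-en-4-yn-1-ol
Conditions: Pd(PPh3)4 (5 mol%), CuI (10 mol%), Et3N, DMF, rt → 50 °C
Reagents that add atoms: none
Why: Sonogashira coupling of the enol triflate with the terminal alkyne, which builds the C6–C7≡C8 unit and leaves the free allylic alcohol and the 9E double bond unchanged.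

**Step 8**
Reactants: 11 (2E)-5-[(4R)-4-[(tert-butyldimethylsilyl)oxy]-2,6,6-trimethylcyclohex-1-en-1-yl]-3-methylpent-2-en-4-yn-1-ol
Product: 12 (2E)-5-[(4R)-4-[(tert-butyldimethylsilyl)oxy]-2,6,6-trimethylcyclohex-1-en-1-yl]-3-methylpent-2-en-4-ynal
Conditions: MnO2 (excess), CH2Cl2, rt
Reagents that add atoms: none
Why: Chemoselective MnO2 oxidation of a primary allylic alcohol to the enal without E/Z scrambling or over-oxidation.

**Step 9**
Reactants: 12 (2E)-5-[(4R)-4-[(tert-butyldimethylsilyl)oxy]-2,6,6-trimethylcyclohex-1-en-1-yl]-3-methylpent-2-en-4-ynal; 13 (triphenylphosphoranylidene)acetaldehyde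
Product: 14 (2E,4E)-7-[(4R)-4-[(tert-butyldimethylsilyl)oxy]-2,6,6-trimethylcyclohex-1-en-1-yl]-5-methylhepta-2,4-dien-6-ynal
Conditions: toluene, 70 °C
Reagents that add atoms: none
Why: Wittig two-carbon homologation with a stabilised formyl ylide, which gives the new C11=C12 bond E and stops after one homologation because the product dienal is less electrophilic than 12.

**Step 10**
Reactants: 15 prop-2-ynoic acid (propiolic acid)
Product: 16 (2E)-2,3-dibromoprop-2-enoic acid
Conditions: Br2 (1.0 equiv), CHCl3, 0 °C → rt, dark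
Reagents that add atoms: bromine (Br2), BrBr
Why: Anti addition of bromine to the alkyne gives the E dibromide, in which the β-bromine is cis to the carboxyl group as the lactonisation requires.

**Step 11**
Reactants: 16 (2E)-2,3-dibromoprop-2-enoic acid; 10 (2E)-3-methylpent-2-en-4-yn-1-ol
Product: 18 (5Z)-3-bromo-5-[(2E)-4-hydroxy-2-methylbut-2-en-1-ylidene]furan-2(5H)-one, via enynoic acid 17 (not isolated)
Conditions: PdCl2(PPh3)2 (5 mol%), CuI (10 mol%), Et3N (3 equiv), MeCN, rt
Reagents that add atoms: none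
Why: Tandem Sonogashira coupling and 5-exo-dig lactonisation, in which the β-bromide of the dibromoacrylate couples first with retention and the cis carboxylate then adds anti across the alkyne, closing the butenolide with the Z exocyclic double bond and keeping the α-bromide for the later coupling.

**Step 12**
Reactants: 18 (5Z)-3-bromo-5-[(2E)-4-hydroxy-2-methylbut-2-en-1-ylidene]furan-2(5H)-one
Product: 19 {(2E)-4-[(2Z)-4-bromo-5-oxofuran-2(5H)-ylidene]-3-methylbut-2-en-1-yl}triphenylphosphonium bromide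
Conditions: PPh3·HBr, CH2Cl2, rt
Reagents that add atoms: triphenylphosphine hydrobromide, [Br-].c1ccccc1[PH+](c1ccccc1)c1ccccc1
Why: Acid-mediated allylic substitution (phosphonium salt formation from an allylic alcohol, the standard carotenoid protocol), which proceeds through the conjugation-stabilised allyl cation and ends at the unhindered primary carbon with the E geometry.

**Step 13**
Reactants: 19 {(2E)-4-[(2Z)-4-bromo-5-oxofuran-2(5H)-ylidene]-3-methylbut-2-en-1-yl}triphenylphosphonium bromide; 14 (2E,4E)-7-[(4R)-4-[(tert-butyldimethylsilyl)oxy]-2,6,6-trimethylcyclohex-1-en-1-yl]-5-methylhepta-2,4-dien-6-ynal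
Product: 21 (5Z)-3-bromo-5-{(2E,4E,6E,8E)-11-[(4R)-4-[(tert-butyldimethylsilyl)oxy]-2,6,6-trimethylcyclohex-1-en-1-yl]-2,9-dimethylundeca-2,4,6,8-tetraen-10-yn-1-ylidene}furan-2(5H)-one, via phosphonium ylide 20 (not isolated)
Conditions: NaN(SiMe3)2 (NaHMDS, 1.0 equiv), THF, −78 °C; then 14, −78 °C → rt, dark; chromatography removes the minor 13Z isomer
Reagents that add atoms: none
Why: Wittig olefination in which the ylide, stabilised through the dienyl system by the lactone carbonyl, forms C13=C14 mainly E, and the hindered non-nucleophilic base avoids opening the lactone.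

**Step 14**
Reactants: 21 (5Z)-3-bromo-5-{(2E,4E,6E,8E)-11-[(4R)-4-[(tert-butyldimethylsilyl)oxy]-2,6,6-trimethylcyclohex-1-en-1-yl]-2,9-dimethylundeca-2,4,6,8-tetraen-10-yn-1-ylidene}furan-2(5H)-one; 9 tributyl{(E)-2-[(1S,4S,6R)-4-[(tert-butyldimethylsilyl)oxy]-2,2,6-trimethyl-7-oxabicyclo[4.1.0]heptan-1-yl]ethenyl}stannane
Product: 22 (5Z)-3-{(E)-2-[(1S,4S,6R)-4-[(tert-butyldimethylsilyl)oxy]-2,2,6-trimethyl-7-oxabicyclo[4.1.0]heptan-1-yl]ethenyl}-5-{(2E,4E,6E,8E)-11-[(4R)-4-[(tert-butyldimethylsilyl)oxy]-2,6,6-trimethylcyclohex-1-en-1-yl]-2,9-dimethylundeca-2,4,6,8-tetraen-10-yn-1-ylidene}furan-2(5H)-one (bis-TBS ether of the target)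
Conditions: Pd2(dba)3 (5 mol%), AsPh3 (40 mol%), DMF, rt → 40 °C, dark
Reagents that add atoms: none
Why: Stille coupling of the α-bromobutenolide with the alkenylstannane with retention at both sp2 carbons, where zerovalent palladium inserts into the activated C–Br bond much faster than it ionises the fully substituted vinyl epoxide carbon.

**Step 15**
Reactants: 22 bis-TBS ether of the target
Product: 23 (5Z)-3-{(E)-2-[(1S,4S,6R)-4-hydroxy-2,2,6-trimethyl-7-oxabicyclo[4.1.0]heptan-1-yl]ethenyl}-5-{(2E,4E,6E,8E)-11-[(4R)-4-hydroxy-2,6,6-trimethylcyclohex-1-en-1-yl]-2,9-dimethylundeca-2,4,6,8-tetraen-10-yn-1-ylidene}furan-2(5H)-one (CNP0180336.1)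
Conditions: Bu4NF (TBAF)/AcOH (1:1, 6 equiv), THF, 0 °C → rt, dark
Reagents that add atoms: none
Why: Fluoride desilylation of both secondary silyl ethers, buffered with acetic acid so that neither the base-sensitive ylidenebutenolide nor the acid-sensitive vinyl epoxide is harmed.

**Compound list**

1 | 2,6,6-trimethylcyclohex-2-ene-1,4-dione (ketoisophorone) | CC1=CC(=O)CC(C)(C)C1=O | starting material
2 | (6R)-2,2,6-trimethylcyclohexane-1,4-dione | C[C@@H]1CC(=O)CC(C)(C)C1=O | intermediate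
3 | (4R,6R)-4-hydroxy-2,2,6-trimethylcyclohexan-1-one | C[C@@H]1C[C@@H](O)CC(C)(C)C1=O | intermediate
4 | (4R,6R)-4-[(tert-butyldimethylsilyl)oxy]-2,2,6-trimethylcyclohexan-1-one | C[C@@H]1C[C@@H](O[Si](C)(C)C(C)(C)C)CC(C)(C)C1=O | intermediate
5 | lithium (4R)-4-[(tert-butyldimethylsilyl)oxy]-2,6,6-trimethylcyclohex-1-en-1-olate | CC1=C(O[Li])C(C)(C)C[C@H](O[Si](C)(C)C(C)(C)C)C1 | intermediate (not isolated)
6 | (4R)-4-[(tert-butyldimethylsilyl)oxy]-2,6,6-trimethylcyclohex-1-en-1-yl trifluoromethanesulfonate | CC1=C(OS(=O)(=O)C(F)(F)F)C(C)(C)C[C@H](O[Si](C)(C)C(C)(C)C)C1 | intermediate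
7 | (E)-1,2-bis(tributylstannyl)ethene | CCCC[Sn](CCCC)(CCCC)/C=C/[Sn](CCCC)(CCCC)CCCC | starting material
8 | tributyl{(E)-2-[(4R)-4-[(tert-butyldimethylsilyl)oxy]-2,6,6-trimethylcyclohex-1-en-1-yl]ethenyl}stannane | CC1=C(/C=C/[Sn](CCCC)(CCCC)CCCC)C(C)(C)C[C@H](O[Si](C)(C)C(C)(C)C)C1 | intermediate
9 | tributyl{(E)-2-[(1S,4S,6R)-4-[(tert-butyldimethylsilyl)oxy]-2,2,6-trimethyl-7-oxabicyclo[4.1.0]heptan-1-yl]ethenyl}stannane | CCCC[Sn](CCCC)(CCCC)/C=C/[C@@]12O[C@]1(C)C[C@@H](O[Si](C)(C)C(C)(C)C)CC2(C)C | intermediate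
10 | (2E)-3-methylpent-2-en-4-yn-1-ol | C#C/C(C)=C/CO | starting material
11 | (2E)-5-[(4R)-4-[(tert-butyldimethylsilyl)oxy]-2,6,6-trimethylcyclohex-1-en-1-yl]-3-methylpent-2-en-4-yn-1-ol | CC1=C(C#C/C(C)=C/CO)C(C)(C)C[C@H](O[Si](C)(C)C(C)(C)C)C1 | intermediate
12 | (2E)-5-[(4R)-4-[(tert-butyldimethylsilyl)oxy]-2,6,6-trimethylcyclohex-1-en-1-yl]-3-methylpent-2-en-4-ynal | CC1=C(C#C/C(C)=C/C=O)C(C)(C)C[C@H](O[Si](C)(C)C(C)(C)C)C1 | intermediate
13 | (triphenylphosphoranylidene)acetaldehyde | O=CC=P(c1ccccc1)(c1ccccc1)c1ccccc1 | starting material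
14 | (2E,4E)-7-[(4R)-4-[(tert-butyldimethylsilyl)oxy]-2,6,6-trimethylcyclohex-1-en-1-yl]-5-methylhepta-2,4-dien-6-ynal | CC1=C(C#C/C(C)=C/C=C/C=O)C(C)(C)C[C@H](O[Si](C)(C)C(C)(C)C)C1 | intermediate
15 | prop-2-ynoic acid | C#CC(=O)O | starting material
16 | (2E)-2,3-dibromoprop-2-enoic acid | OC(=O)/C(Br)=C\Br | intermediate
17 | (2E,6E)-2-bromo-8-hydroxy-6-methylocta-2,6-dien-4-ynoic acid | OC(=O)/C(Br)=C\C#C/C(C)=C/CO | intermediate (not isolated)
18 | (5Z)-3-bromo-5-[(2E)-4-hydroxy-2-methylbut-2-en-1-ylidene]furan-2(5H)-one | OC/C=C(C)/C=C1C=C(Br)C(=O)O/1 | intermediate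
19 | {(2E)-4-[(2Z)-4-bromo-5-oxofuran-2(5H)-ylidene]-3-methylbut-2-en-1-yl}triphenylphosphonium bromide | [Br-].c1ccccc1[P+](c1ccccc1)(c1ccccc1)C/C=C(C)/C=C1C=C(Br)C(=O)O/1 | intermediate
20 | ylide of 19, (2E)-4-[(2Z)-4-bromo-5-oxofuran-2(5H)-ylidene]-3-methyl-1-(triphenylphosphonio)but-2-en-1-ide | c1ccccc1[P+](c1ccccc1)(c1ccccc1)[CH-]/C=C(C)/C=C1C=C(Br)C(=O)O/1 | intermediate (not isolated)
21 | (5Z)-3-bromo-5-{(2E,4E,6E,8E)-11-[(4R)-4-[(tert-butyldimethylsilyl)oxy]-2,6,6-trimethylcyclohex-1-en-1-yl]-2,9-dimethylundeca-2,4,6,8-tetraen-10-yn-1-ylidene}furan-2(5H)-one | CC1=C(C#C/C(C)=C/C=C/C=C/C=C(C)/C=C2C=C(Br)C(=O)O/2)C(C)(C)C[C@H](O[Si](C)(C)C(C)(C)C)C1 | intermediate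
22 | bis-TBS ether of the target (full name in step 14) | CC1=C(C#C/C(C)=C/C=C/C=C/C=C(C)/C=C2C=C(/C=C/[C@@]34O[C@]3(C)C[C@@H](O[Si](C)(C)C(C)(C)C)CC4(C)C)C(=O)O/2)C(C)(C)C[C@H](O[Si](C)(C)C(C)(C)C)C1 | intermediate
23 | (5Z)-3-{(E)-2-[(1S,4S,6R)-4-hydroxy-2,2,6-trimethyl-7-oxabicyclo[4.1.0]heptan-1-yl]ethenyl}-5-{(2E,4E,6E,8E)-11-[(4R)-4-hydroxy-2,6,6-trimethylcyclohex-1-en-1-yl]-2,9-dimethylundeca-2,4,6,8-tetraen-10-yn-1-ylidene}furan-2(5H)-one | CC1=C(C#C/C(C)=C/C=C/C=C/C=C(C)/C=C2C=C(/C=C/[C@@]34O[C@]3(C)C[C@@H](O)CC4(C)C)C(=O)O/2)C(C)(C)C[C@H](O)C1 | target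

**Step count**

Total: 15 steps. Longest linear sequence: 10 steps (1 → 2 → 3 → 4 → 6 → 11 → 12 → 14 → 21 → 22 → 23).

**Steps most likely to fail, with fallbacks**

Step 6 (the proposed new epoxidation). The chiral dioxirane may fail to override the substrate's syn bias on this hindered tetrasubstituted alkene, or may attack the stannylvinyl group. The fallback uses known chemistry only, sets out from 6 and comes back at 9. Carbonylation of 6 (Pd(OAc)2, PPh3, CO, MeOH, Et3N, DMF) gives methyl (4R)-4-[(tert-butyldimethylsilyl)oxy]-2,6,6-trimethylcyclohex-1-ene-1-carboxylate F1. Reduction with iBu2AlH gives the allylic alcohol F2. Sharpless epoxidation (Ti(OiPr)4, D-(−)-diethyl tartrate, tBuOOH, 4 Å sieves, CH2Cl2, −20 °C) delivers oxygen anti to the silyloxy group and gives the epoxy alcohol F3. Dess–Martin oxidation gives the epoxy aldehyde F4, Ohira–Bestmann homologation (dimethyl (1-diazo-2-oxopropyl)phosphonate, K2CO3, MeOH) gives the epoxy alkyne F5, and hydrostannation (Bu3SnH, PdCl2(PPh3)2, THF) gives 9.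

Step 13 (Wittig with the ylide on the bromo-ylidenebutenolide). The ylide may be too stabilised to react, the lactone may not survive the base, or salt 19 may not form cleanly in step 12. The fallback reverses the polarity so that the butenolide only ever reacts as an aldehyde; it sets out from 11 and 18 and comes back at 21, by-passing steps 12 and 13. PPh3·HBr (CH2Cl2) turns 11 into the C11 phosphonium bromide F6. MnO2 oxidises 18 to the enal F7, which 13 (toluene, 70 °C) lengthens to the dienal F8. NaN(SiMe3)2 converts F6 into the ylide F9, which adds to F8 and forms C11=C12 of 21.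

Step 14 (Stille coupling on the complete polyene). The bromo polyene may decompose, or palladium may open the vinyl epoxide, at the most valuable stage. The fallback moves the cross-coupling to the small bromobutenolide and makes the Wittig reaction the last C–C bond formation; it sets out from 18 and 9 and comes back at 22. Stille coupling of 9 with 18 (same catalyst) gives the epoxy butenolide alcohol F10. CBr4/PPh3 gives the allylic bromide F11, PPh3 (MeCN) gives the phosphonium bromide F12, and its ylide F13 (NaN(SiMe3)2, THF, −78 °C) is condensed with dienal 14 to give 22.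

**Further compounds**

F1 | step 6 | methyl (4R)-4-[(tert-butyldimethylsilyl)oxy]-2,6,6-trimethylcyclohex-1-ene-1-carboxylate | CC1=C(C(=O)OC)C(C)(C)C[C@H](O[Si](C)(C)C(C)(C)C)C1
F2 | step 6 | [(4R)-4-[(tert-butyldimethylsilyl)oxy]-2,6,6-trimethylcyclohex-1-en-1-yl]methanol | CC1=C(CO)C(C)(C)C[C@H](O[Si](C)(C)C(C)(C)C)C1
F3 | step 6 | [(1R,4S,6R)-4-[(tert-butyldimethylsilyl)oxy]-2,2,6-trimethyl-7-oxabicyclo[4.1.0]heptan-1-yl]methanol | OC[C@@]12O[C@]1(C)C[C@@H](O[Si](C)(C)C(C)(C)C)CC2(C)C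
F4 | step 6 | (1S,4S,6R)-4-[(tert-butyldimethylsilyl)oxy]-2,2,6-trimethyl-7-oxabicyclo[4.1.0]heptane-1-carbaldehyde | O=C[C@@]12O[C@]1(C)C[C@@H](O[Si](C)(C)C(C)(C)C)CC2(C)C
F5 | step 6 | (1R,4S,6R)-4-[(tert-butyldimethylsilyl)oxy]-1-ethynyl-2,2,6-trimethyl-7-oxabicyclo[4.1.0]heptane | C#C[C@@]12O[C@]1(C)C[C@@H](O[Si](C)(C)C(C)(C)C)CC2(C)C
F6 | step 13 | {(2E)-5-[(4R)-4-[(tert-butyldimethylsilyl)oxy]-2,6,6-trimethylcyclohex-1-en-1-yl]-3-methylpent-2-en-4-yn-1-yl}triphenylphosphonium bromide | CC1=C(C#C/C(C)=C/C[P+](c2ccccc2)(c2ccccc2)c2ccccc2)C(C)(C)C[C@H](O[Si](C)(C)C(C)(C)C)C1.[Br-]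
F7 | step 13 | (2E)-4-[(2Z)-4-bromo-5-oxofuran-2(5H)-ylidene]-3-methylbut-2-enal | O=C/C=C(C)/C=C1C=C(Br)C(=O)O/1
F8 | step 13 | (2E,4E)-6-[(2Z)-4-bromo-5-oxofuran-2(5H)-ylidene]-5-methylhexa-2,4-dienal | O=C/C=C/C=C(C)/C=C1C=C(Br)C(=O)O/1
F9 | step 13 | ylide of F6, (2E)-5-[(4R)-4-[(tert-butyldimethylsilyl)oxy]-2,6,6-trimethylcyclohex-1-en-1-yl]-3-methyl-1-(triphenylphosphonio)pent-2-en-4-yn-1-ide | CC1=C(C#C/C(C)=C/[CH-][P+](c2ccccc2)(c2ccccc2)c2ccccc2)C(C)(C)C[C@H](O[Si](C)(C)C(C)(C)C)C1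
F10 | step 14 | (5Z)-3-{(E)-2-[(1S,4S,6R)-4-[(tert-butyldimethylsilyl)oxy]-2,2,6-trimethyl-7-oxabicyclo[4.1.0]heptan-1-yl]ethenyl}-5-[(2E)-4-hydroxy-2-methylbut-2-en-1-ylidene]furan-2(5H)-one | OC/C=C(C)/C=C1C=C(/C=C/[C@@]23O[C@]2(C)C[C@@H](O[Si](C)(C)C(C)(C)C)CC3(C)C)C(=O)O/1
F11 | step 14 | (5Z)-5-[(2E)-4-bromo-2-methylbut-2-en-1-ylidene]-3-{(E)-2-[(1S,4S,6R)-4-[(tert-butyldimethylsilyl)oxy]-2,2,6-trimethyl-7-oxabicyclo[4.1.0]heptan-1-yl]ethenyl}furan-2(5H)-one | BrC/C=C(C)/C=C1C=C(/C=C/[C@@]23O[C@]2(C)C[C@@H](O[Si](C)(C)C(C)(C)C)CC3(C)C)C(=O)O/1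
F12 | step 14 | phosphonium bromide from F11 and PPh3 (Ph3P+ in place of the allylic Br) | [Br-].c1ccccc1[P+](c1ccccc1)(c1ccccc1)C/C=C(C)/C=C1C=C(/C=C/[C@@]23O[C@]2(C)C[C@@H](O[Si](C)(C)C(C)(C)C)CC3(C)C)C(=O)O/1
F13 | step 14 | ylide of F12 | c1ccccc1[P+](c1ccccc1)(c1ccccc1)[CH-]/C=C(C)/C=C1C=C(/C=C/[C@@]23O[C@]2(C)C[C@@H](O[Si](C)(C)C(C)(C)C)CC3(C)C)C(=O)O/1
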